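## Retrosynthetic overview

1. The C16–O ester bond is cut last. The target comes from unprotected caffeic acid 14 and the unprotected triol acid 13, joined by a protecting-group-free acylation (key step).
2. 13 comes from 12 by global O-demethylation. C15 is set by a Ru-BINAP hydrogenation, and C1 and C11 are set together by one Ir hydrogenation of the triene 10.
3. The side-chain bond C12–C13 comes from alkenylboronate 8 and isoprene monoxide 9. The boronate 8 is made from the isopropenyl group.
4. The arene comes from a [3+3] benzannulation of formylated (R)-carvone with methyl 4-methoxyacetoacetate.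
5. Ring order: the carbocycle and C4 come from carvone, the benzoate ring is built on it in step 2, and the caffeoyl ring arrives intact in step 9.

Convention and assumption: positions use serrulatane numbering (C1 = ring CH–CH3, C4 = ring CH bearing the side chain, C11 and C15 = side-chain CH–CH3, C16 = CH2O, C19 = CO2H). Chiral catalysts and immobilised lipase are bought.

## Route

Step 1
Reactants: 1 (R)-(−)-carvone; 2 ethyl formate
Product: 3 (5S,6Z)-6-(hydroxymethylidene)-2-methyl-5-(prop-1-en-2-yl)cyclohex-2-en-1-one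
Conditions: NaOMe, toluene, 0 → 23 °C; 1 M HCl
Reagents that add atoms: none
Why: This crossed Claisen formylation goes to the only α′-CH2 (future C10) because only there does a stable β-keto-aldehyde enolate form, and the non-acidic carvone stereocentre (future C4) is kept.

Step 2
Reactants: 3 hydroxymethylene carvone; 4 methyl 4-methoxy-3-oxobutanoate
Product: 6 methyl (8S)-3-hydroxy-4-methoxy-5-methyl-8-(prop-1-en-2-yl)-7,8-dihydronaphthalene-2-carboxylate, via Knoevenagel adduct 5 (not isolated)
Conditions: piperidine/AcOH (20 mol %), MeOH, 23 °C; then NaOMe (2.5 equiv), 65 °C; 1 M HCl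
Reagents that add atoms: none
Why: In this [3+3] benzannulation (hydroxymethylene ketone plus β-keto ester phenol synthesis), Knoevenagel condensation joins the most acidic CH2 of 4 to the formyl carbon, then the methoxy-bearing CH2 closes by aldol condensation on the ring ketone and enolisation gives the arene, so CO2Me, OH and OMe fall on C6, C7 and C8 without regiochemical choice and C4 is untouched.

Step 3
Reactants: 6 phenol
Product: 7 methyl (8S)-3,4-dimethoxy-5-methyl-8-(prop-1-en-2-yl)-7,8-dihydronaphthalene-2-carboxylate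
Conditions: MeI, K2CO3, DMF, 40 °C
Reagents that add atoms: iodomethane, CI
Why: Williamson O-methylation masks the acidic phenol, which would otherwise be O-allylated by the π-allyl-palladium species of step 5.

Step 4
Reactants: 7 dimethyl ether
Product: 8 methyl (8S)-3,4-dimethoxy-5-methyl-8-[(1E)-1-(4,4,5,5-tetramethyl-1,3,2-dioxaborolan-2-yl)prop-1-en-2-yl]-7,8-dihydronaphthalene-2-carboxylate
Conditions: B2pin2, trans-[RhCl(CO)(PPh3)2] (5 mol %), toluene–MeCN 3:1, 80 °C
Reagents that add atoms: bis(pinacolato)diboron, CC1(C)OB(OC1(C)C)B1OC(C)(C)C(C)(C)O1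
Why: Rh-catalysed dehydrogenative borylation (boryl insertion, then β-hydride elimination) attacks only the unhindered 1,1-disubstituted alkene and places boron trans to the bulky ring carbon, which fixes the E geometry needed in step 7.

Step 5
Reactants: 8 alkenylboronate; 9 2-methyl-2-vinyloxirane (isoprene monoxide, racemic)
Product: 10 methyl (8S)-8-[(2E,5E)-7-hydroxy-6-methylhepta-2,5-dien-2-yl]-3,4-dimethoxy-5-methyl-7,8-dihydronaphthalene-2-carboxylate
Conditions: Pd(PPh3)4 (5 mol %), K3PO4, THF–H2O 10:1, 50 °C; the minor 5Z isomer is removed on AgNO3–silica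
Reagents that add atoms: none
Why: In this Suzuki–Miyaura/Tsuji–Trost type 1,4-coupling of an alkenylboronate with a vinyl epoxide, the π-allyl-palladium alkoxide couples at its unhindered CH2 terminus with retention of the boronate geometry and gives mainly the E allylic alcohol.

Step 6
Reactants: 10 dienol
Product: 11 methyl (8S)-8-[(2E,6R)-7-hydroxy-6-methylhept-2-en-2-yl]-3,4-dimethoxy-5-methyl-7,8-dihydronaphthalene-2-carboxylate
Conditions: Ru(OAc)2[(R)-BINAP] (1 mol %), H2 (100 atm), MeOH, 20 °C
Reagents that add atoms: none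
Why: Noyori hydroxyl-assisted asymmetric hydrogenation reduces only the allylic-alcohol alkene, and (R)-BINAP adds H2 to the same enantioface as in geraniol → (S)-citronellol, which for this E-2-methyl allylic alcohol sets 15R.

Step 7
Reactants: 11 alcohol
Product: 12 methyl (5R,8S)-8-[(2S,6R)-7-hydroxy-6-methylheptan-2-yl]-3,4-dimethoxy-5-methyl-5,6,7,8-tetrahydronaphthalene-2-carboxylate
Conditions: [Ir(cod)(L*)]BArF (2 mol %; L* = bicyclic pyridine–phosphinite, the antipode that leads to the 1R,11S product), H2 (50 bar), CH2Cl2, 23 °C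
Reagents that add atoms: none
Why: In this Ir–N,P asymmetric hydrogenation of unfunctionalised trisubstituted alkenes the vinylic H of both alkenes sits in the hindered quadrant, so one catalyst face delivers 1R (methyl trans to the side chain) at the ring alkene and 11S at the E side-chain alkene.

Step 8
Reactants: 12 protected alcohol
Product: 13 (5R,8S)-3,4-dihydroxy-8-[(2S,6R)-7-hydroxy-6-methylheptan-2-yl]-5-methyl-5,6,7,8-tetrahydronaphthalene-2-carboxylic acid
Conditions: AlBr3, EtSH, CH2Cl2, 0 → 23 °C
Reagents that add atoms: none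
Why: Hard-acid/soft-nucleophile dealkylation (SN2 of the thiol at the three aluminium-activated O–CH3 groups) frees the catechol and the acid in one operation and touches neither the primary alcohol nor any stereocentre.

Step 9
Reactants: 13 triol acid; 14 caffeic acid
Product: 15 target CNP0492979.1
Conditions: Novozym 435 (immobilised CAL-B), 14 (5 equiv), 2-methyl-2-butanol, 4 Å MS, 60 °C, N2
Reagents that add atoms: none
Why: Proposed new method: protecting-group-free lipase esterification of an alcohol that also carries a free salicylic-type acid and a catechol, with unprotected caffeic acid as acyl donor; the Ser105 acyl-enzyme can form only from the flat unhindered E-cinnamic acid (the flanked, H-bonded benzoic acid of 13 does not fit the acyl channel) and is intercepted only by the aliphatic C16–OH because phenols are too weak as nucleophiles and aryl esters are cleaved again, while sieves remove water and drive the equilibrium and no stereocentre is touched; the closest known reaction type is the CAL-B esterification of caffeic acid with simple primary alcohols (alkyl caffeates, CAPE).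

## Compound list

1 | (R)-(−)-carvone | CC1=CC[C@H](CC1=O)C(C)=C | starting material
2 | ethyl formate | CCOC=O | starting material
3 | (5S,6Z)-6-(hydroxymethylidene)-2-methyl-5-(prop-1-en-2-yl)cyclohex-2-en-1-one | CC1=CC[C@@H](C(C)=C)/C(=C/O)C1=O | intermediate
4 | methyl 4-methoxy-3-oxobutanoate | COCC(=O)CC(=O)OC | starting material
5 | methyl 2-(methoxyacetyl)-3-[(6R)-3-methyl-2-oxo-6-(prop-1-en-2-yl)cyclohex-3-en-1-yl]prop-2-enoate (labile C-1 epimers, E/Z, tautomers) | COCC(=O)C(C(=O)OC)=CC1C(=O)C(C)=CC[C@H]1C(C)=C | intermediate (not isolated)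
6 | methyl (8S)-3-hydroxy-4-methoxy-5-methyl-8-(prop-1-en-2-yl)-7,8-dihydronaphthalene-2-carboxylate | COC(=O)c1cc2c(c(OC)c1O)C(C)=CC[C@H]2C(C)=C | intermediate
7 | methyl (8S)-3,4-dimethoxy-5-methyl-8-(prop-1-en-2-yl)-7,8-dihydronaphthalene-2-carboxylate | COC(=O)c1cc2c(c(OC)c1OC)C(C)=CC[C@H]2C(C)=C | intermediate
8 | methyl (8S)-3,4-dimethoxy-5-methyl-8-[(1E)-1-(pinacolboryl)prop-1-en-2-yl]-7,8-dihydronaphthalene-2-carboxylate | COC(=O)c1cc2c(c(OC)c1OC)C(C)=CC[C@H]2/C(C)=C/B1OC(C)(C)C(C)(C)O1 | intermediate
9 | 2-methyl-2-vinyloxirane (racemic) | CC1(CO1)C=C | starting material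
10 | methyl (8S)-8-[(2E,5E)-7-hydroxy-6-methylhepta-2,5-dien-2-yl]-3,4-dimethoxy-5-methyl-7,8-dihydronaphthalene-2-carboxylate | COC(=O)c1cc2c(c(OC)c1OC)C(C)=CC[C@H]2/C(C)=C/C/C=C(\C)CO | intermediate
11 | methyl (8S)-8-[(2E,6R)-7-hydroxy-6-methylhept-2-en-2-yl]-3,4-dimethoxy-5-methyl-7,8-dihydronaphthalene-2-carboxylate | COC(=O)c1cc2c(c(OC)c1OC)C(C)=CC[C@H]2/C(C)=C/CC[C@@H](C)CO | intermediate
12 | methyl (5R,8S)-8-[(2S,6R)-7-hydroxy-6-methylheptan-2-yl]-3,4-dimethoxy-5-methyl-5,6,7,8-tetrahydronaphthalene-2-carboxylate | COC(=O)c1cc2c(c(OC)c1OC)[C@H](C)CC[C@H]2[C@@H](C)CCC[C@@H](C)CO | intermediate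
13 | (5R,8S)-3,4-dihydroxy-8-[(2S,6R)-7-hydroxy-6-methylheptan-2-yl]-5-methyl-5,6,7,8-tetrahydronaphthalene-2-carboxylic acid | OC(=O)c1cc2c(c(O)c1O)[C@H](C)CC[C@H]2[C@@H](C)CCC[C@@H](C)CO | intermediate
14 | caffeic acid | OC(=O)/C=C/c1ccc(O)c(O)c1 | starting material
15 | CNP0492979.1, the 16-O-(E)-caffeate of 13 | C[C@H](CCC[C@H](C)[C@@H]1CC[C@@H](C)c2c1cc(C(=O)O)c(O)c2O)COC(=O)/C=C/c1ccc(O)c(O)c1 | target

## Step count

- Total step count: 9.
- Longest linear sequence: 9, from 1 to 15.

## Steps most likely to fail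

**Step 2 (benzannulation).**
- Risk: the adduct may stop at a 3-acyl-2-pyranone, or 4 may add to the enone in a Michael reaction.
- Fallback: a known catechol annulation through an electron-poor pyranone, from 1 back to 7.
- The kinetic α′-enolate of 1 (LDA, THF, −78 °C) is added to dimethyl (methoxymethylene)malonate. Acidic work-up closes the adduct to methyl (5S)-8-methyl-2-oxo-5-(prop-1-en-2-yl)-5,6-dihydro-2H-chromene-3-carboxylate F1.
- Heating F1 with 1,1,2-trimethoxyethene in mesitylene at 150 °C gives 7 directly by inverse-demand Diels–Alder reaction and aromatisation. Steps 1 to 3 are bypassed.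

**Step 7 (double hydrogenation).**
- Risk: the catalyst must override the steric bias of the C4 substituent at the ring alkene, next to the peri-methoxy group, and must not isomerise the side-chain alkene.
- Fallback: two separately matched reductions, from 11 back to 12.
- An Ir–PHOX type catalyst (NeoPHOX, the antipode for 1R, 5 bar H2) reduces aryl-conjugated alkenes but is almost inert to purely alkyl-substituted ones. It gives methyl (5R,8S)-8-[(2E,6R)-7-hydroxy-6-methylhept-2-en-2-yl]-3,4-dimethoxy-5-methyl-5,6,7,8-tetrahydronaphthalene-2-carboxylate F2, which is purified from its C1 epimer.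
- The pyridine–phosphinite catalyst at 50 bar, in the antipode that sets 11S, then gives 12.

**Step 9 (new step).**
- Risk: caffeic acid is a slow acyl donor, and 13 may bind poorly or acidify the enzyme.
- Fallback: known chemistry from 12 back to 15, bypassing step 8.
- Saponification (KOH, MeOH–H2O, reflux) gives (5R,8S)-8-[(2S,6R)-7-hydroxy-6-methylheptan-2-yl]-3,4-dimethoxy-5-methyl-5,6,7,8-tetrahydronaphthalene-2-carboxylic acid F3.
- Acylation with 3,4-dimethoxycinnamoyl chloride (pyridine, DMAP, CH2Cl2) follows, and the aqueous NaHCO3 work-up hydrolyses the mixed anhydride. This gives (5R,8S)-8-{(2S,6R)-7-[(E)-3-(3,4-dimethoxyphenyl)prop-2-enoyloxy]-6-methylheptan-2-yl}-3,4-dimethoxy-5-methyl-5,6,7,8-tetrahydronaphthalene-2-carboxylic acid F4.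
- BBr3 (CH2Cl2, −78 → 0 °C) cleaves the four aryl methyl ethers and gives 15.

## Further compounds

F1 | step 2 | methyl (5S)-8-methyl-2-oxo-5-(prop-1-en-2-yl)-5,6-dihydro-2H-chromene-3-carboxylate | COC(=O)C1=CC2=C(OC1=O)C(C)=CC[C@H]2C(C)=C
F2 | step 7 | methyl (5R,8S)-8-[(2E,6R)-7-hydroxy-6-methylhept-2-en-2-yl]-3,4-dimethoxy-5-methyl-5,6,7,8-tetrahydronaphthalene-2-carboxylate | COC(=O)c1cc2c(c(OC)c1OC)[C@H](C)CC[C@H]2/C(C)=C/CC[C@@H](C)CO
F3 | step 9 | (5R,8S)-8-[(2S,6R)-7-hydroxy-6-methylheptan-2-yl]-3,4-dimethoxy-5-methyl-5,6,7,8-tetrahydronaphthalene-2-carboxylic acid | OC(=O)c1cc2c(c(OC)c1OC)[C@H](C)CC[C@H]2[C@@H](C)CCC[C@@H](C)CO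
F4 | step 9 | (5R,8S)-8-{(2S,6R)-7-[(E)-3-(3,4-dimethoxyphenyl)prop-2-enoyloxy]-6-methylheptan-2-yl}-3,4-dimethoxy-5-methyl-5,6,7,8-tetrahydronaphthalene-2-carboxylic acid | OC(=O)c1cc2c(c(OC)c1OC)[C@H](C)CC[C@H]2[C@@H](C)CCC[C@@H](C)COC(=O)/C=C/c1ccc(OC)c(OC)c1
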